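## The problem

Terpenoid numbering is used throughout: ring A is C1–C5 and C10, ring B is C5–C10, and C11 is the oxymethylene on C9.

Target 21 joins 6,8-dimethoxycoumarin through its C7 oxygen and C11 to a rearranged drimane bicycle. Ring A carries an axial hydroxyl at C3 next to a gem-dimethyl C4. Ring B holds the C5=C6 double bond, a methyl at C8 and a quaternary C9 bearing a methyl and C11. The stereocentres C8, C9 and C10 are contiguous: C8 can direct bond formation at C9 on a ring, C8 and C9 together fix C10 if it can equilibrate, and C10 fixes the chair of ring A in which the C3 hydroxyl is axial. C11 is a neopentyl carbon flanked by two methines, so substitution there is slow and prone to rearrangement, and the ether is better closed at the aryl carbon. The coumarin lactone tolerates neither hydride, organometallics nor prolonged alkoxide, so it must arrive late. The C5=C6 alkene lies next to H10 and can slip to C5=C10 under acid, and electrophilic oxidants would attack it. The enabling feature is that, with a carbonyl at C5, C8, C9 and C10 are C4, the β-carbon and the α-carbon of a 3,4-dimethylcyclohexenone. C9 can then accept C11 as a nucleophile, C10 becomes an enolate carbon, and the C5 carbonyl becomes the aldol acceptor that closes ring A.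

## Retrosynthesis

**Aryl ether.** The C7(aryl)–O bond of 21 is cut to give diol 17 and 7-bromo-6,8-dimethoxycoumarin 20. Cutting O–C11 instead would require substitution at a neopentyl carbon by a doubly ortho-substituted phenoxide. The forward step is a palladium-catalysed etherification that must prefer the primary hydroxyl of 17 over the shielded axial C3 hydroxyl and spare the lactone. Bromide 20 is reached from isofraxidin 18 through triflate 19.

**Hydroxyl groups.** The C11 hydroxyl of 17 is traced to the C–Si bond of silane 16, and the C3 carbinol of 16 to ketone 15. Silicon serves as a masked hydroxyl that survives enolate chemistry and hydride, so no protecting group is needed. A dimethylphenylsilyl group is preferred to an alkoxysilyl group, which would exchange its alkoxy ligand in methoxide and tert-butoxide. The forward steps are an equatorial hydride delivery to C3 and a silane oxidation that uses no electrophile, because of the C5=C6 alkene.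

**Gem-dimethyl group.** The two C4–CH3 bonds of 15 are cut to give enone 13. Double methylation of the extended enolate of a C4=C5 enone moves the alkene to C5=C6 in the same operation. The forward step must remove H6 and not H10.

**Key disconnection.** Enone 13 is cut at C9–C11, C10–C1 and C4=C5 to give (S)-3,4-dimethylcyclohex-2-en-1-one 5, Grignard reagent 7 and 3-(trimethylsilyl)but-3-en-2-one 8. The cut removes ring A, two stereocentres and the quaternary centre at once and leaves a monocycle with one stereocentre. The alternative order, ring A first and ring B annulated onto it, would have no resident stereocentre to direct C9. The forward reaction must add C11 anti to the C8 methyl, keep the enolate at C10 and close ring A in the fused sense.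

**Chiral enone.** Enone 5 is traced through silyl enol ether 4 and (S)-4-methylcyclohex-2-en-1-one 3 to silyl enol ether 2 and 4-methylcyclohexanone 1. The C3 methyl of 5 comes from a cuprate, and both alkenes from silyl enol ether dehydrogenation. The only stereochemical demand is the enantioselective deprotonation of symmetric ketone 1.

**Grignard reagent.** Reagent 7 is made from (chloromethyl)dimethylphenylsilane 6 and magnesium.

## Roads not taken

**Alternative 1:** Ring B is cut at C7–C8 and C9–C10. A Diels–Alder reaction of 2,2-dimethyl-3-vinylcyclohex-3-en-1-one A1 with tiglaldehyde A2, under a chiral oxazaborolidinium Lewis acid and with the formyl group exo, would give keto aldehyde A3.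
- Merits: one catalytic step forms ring B, all of C8, C9 and C10, and the C5=C6 alkene with the gem-dimethyl group already in place. C11 arrives as an aldehyde, so one hydride reagent could give diol 17 directly. This road is shorter and avoids both the dienolate methylation and the silane oxidation.
- Weak points: A2 is an α,β-disubstituted enal and among the least reactive dienophiles. It must bond through its fully substituted carbon to the ring-bound terminus of A1, creating the quaternary C9 next to C10. The two alkyl groups on the diene direct the regiochemistry in opposite senses. The ketone of A1 competes with the aldehyde for the boron centre. Exo selectivity and face selectivity would both rest on the catalyst, in a substrate class where neither is assured.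
- Comparison: the chosen plan is longer, but every stereocentre is set by substrate control of a kind with close analogy, and the absolute configuration comes from a well-studied desymmetrisation.

**Alternative 2:** The C5=C6 bond is cut. Reductive coupling of keto aldehyde A4 with low-valent titanium (TiCl3, trivalent titanium, with zinc–copper couple) would close ring B and give bis-silyl ether A5.
- Merits: the alkene can only form between C5 and C6, which is better than the regiochemical demand of step 7 here, and the silyl ethers should be tolerated.
- Weak points: the step creates no stereocentre. The contiguous C8, C9 and C10 of A4, including the quaternary C9, would have to be built on an open chain without ring B as a template. C10 of A4 is α to the ketone and epimerisable. The C5 ketone is flanked by a quaternary and a branched carbon, and titanium is needed in large excess.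
- Comparison: the chosen plan uses ring B itself to relay stereochemistry, and pays for that with an alkene position that must be controlled in step 7.

**Alternative 3:** The C9–C10 bond is cut. Cobalt hydride, from Co(salen) (divalent cobalt), an N-fluoropyridinium oxidant and PhSiH3, would transfer hydrogen to the methylene of diene A6. The tertiary C9 radical would close ring B on C10, and loss of H6 would give silyl ether A7, one deprotection from 21.
- Merits: the aryl ether is made early at an unhindered allylic carbon from 18. This removes the weakest step of the chosen plan, and the route is convergent and neutral.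
- Weak points: the C9 radical is planar, so C9 and C10 would both be set by a chair-like transition state biased only by the C8 methyl. The cyclised C5 radical can lose H10 as well as H6. The electron-poor coumarin alkene is an acceptor for a nucleophilic tertiary radical. Hydrogen transfer to the ring A alkene competes.
- Comparison: the chosen plan sets the same two centres by anti addition and equilibration on a ring, and pays for that with a hindered late etherification.

Key step: step 6

Assumption: the (R,R)-amide is taken to remove the same enantiotopic proton of 4-methylcyclohexanone as of 4-tert-butylcyclohexanone, which leads to the (S)-enol ether; if the sense is opposite, the (S,S)-amine is used.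

## Route

Step 1
Reactants: 1 4-methylcyclohexanone
Product: 2 (S)-trimethyl[(4-methylcyclohex-1-en-1-yl)oxy]silane
Conditions: (R,R)-bis(1-phenylethyl)amine, n-BuLi, LiCl, THF, −78 °C; then Me3SiCl and 1, −100 → −78 °C
Reagents that add atoms: chlorotrimethylsilane, C[Si](C)(C)Cl
Why: Enantioselective deprotonation by a chiral lithium amide with internal silyl quench; the amide distinguishes the two enantiotopic axial α-protons, which makes C4 (later C8) stereogenic, and any shortfall in enantiomeric purity should be removable by recrystallisation of diol 17.

Step 2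
Reactants: 2 (S)-trimethyl[(4-methylcyclohex-1-en-1-yl)oxy]silane
Product: 3 (S)-4-methylcyclohex-2-en-1-one
Conditions: Pd(OAc)2 (10 mol %), O2 (1 atm), DMSO, 25 °C
Reagents that add atoms: none
Why: Saegusa–Ito oxidation; the palladium enolate formed at C2 loses the C3 hydride, so the alkene appears on the side fixed by the enol ether and the C4 stereocentre is untouched under these neutral conditions.

Step 3
Reactants: 3 (S)-4-methylcyclohex-2-en-1-one
Product: 4 trimethyl{[(3R,4S)-3,4-dimethylcyclohex-1-en-1-yl]oxy}silane
Conditions: Me2CuLi, Me3SiCl, THF, −78 °C; then Et3N, aq. NaHCO3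
Reagents that add atoms: lithium dimethylcuprate, [Li+].C[Cu-]C; chlorotrimethylsilane, C[Si](C)(C)Cl
Why: Cuprate conjugate addition with in situ silylation fixes the enol ether toward C2; the methyl should enter anti to the C4 methyl, although this new centre is erased in step 4.

Step 4
Reactants: 4 trimethyl{[(3R,4S)-3,4-dimethylcyclohex-1-en-1-yl]oxy}silane
Product: 5 (S)-3,4-dimethylcyclohex-2-en-1-one
Conditions: Pd(OAc)2 (10 mol %), O2 (1 atm), DMSO, 25 °C
Reagents that add atoms: none
Why: Second Saegusa–Ito oxidation; only C3 carries a hydrogen β to the palladium-bound C2, so the trisubstituted enone forms and C4 keeps its S configuration.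

Step 5
Reactants: 6 (chloromethyl)dimethylphenylsilane
Product: 7 [(dimethylphenylsilyl)methyl]magnesium chloride
Conditions: Mg, 1,2-dibromoethane (cat.), THF, reflux
Reagents that add atoms: magnesium, [Mg]
Why: Standard Grignard formation from an α-silyl alkyl chloride; the reagent is a hydroxymethyl anion equivalent whose silicon carries only carbon ligands and so resists the alkoxide bases of steps 6 and 7.

Step 6
Reactants: 5 (S)-3,4-dimethylcyclohex-2-en-1-one; 7 [(dimethylphenylsilyl)methyl]magnesium chloride; 8 3-(trimethylsilyl)but-3-en-2-one
Product: 13 (4aR,5R,6S)-5-[(dimethylphenylsilyl)methyl]-5,6-dimethyl-4,4a,5,6,7,8-hexahydronaphthalen-2(3H)-one, via magnesium enolate 9 (not isolated), via silyl diketone 10 (not isolated), via diketone 11 (not isolated), via ketol 12 (not isolated)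
Conditions: CuBr·SMe2 (10 mol %), THF, −78 → −30 °C; then 8, −78 → 0 °C; then NaOMe, MeOH, 25 → 60 °C
Reagents that add atoms: none
Why: Transmetalation of 7 to CuBr·SMe2 gives a silylmethylcopper species (monovalent copper) that adds to the β-carbon C9 of 5 through a π-complex and a trivalent-copper adduct, forming C9–C11 and leaving magnesium enolate 9 regiodefined at C10; the closest known reaction type is the copper-catalysed conjugate addition of Grignard reagents to 3,4-dialkylcyclohexenones with enolate trapping. C9 is controlled by C8: allylic 1,2-strain with the C9 methyl holds the C8 methyl pseudoaxial, so the reagent should enter axially on the opposite face and the two methyls end cis. Enolate 9 then adds through C10 to the α-silyl enone 8 (Michael addition, C10–C1), the silicon stabilising the new α-carbanion so that 10 does not add a second molecule of 8 and 8 does not polymerise. Methoxide cleaves the C–Si bond of 10 to give diketone 11, whose methyl ketone enolate attacks the C5 carbonyl in a 6-(enolendo)-exo-trig aldol addition to ketol 12, and E1cB loss of water gives the C4=C5 enone of 13 and closes ring A; this is the α-silyl vinyl ketone variant of the Robinson annulation. C10 stays enolisable in 10 to 12 and should equilibrate under methoxide to the epimer with C1 equatorial on ring B, cis to the axial C9 methyl and anchored by the equatorial C8 methyl, so that H10 ends trans to the C9 methyl. The step needs 1,4- over 1,2-addition, secured by copper; retention of the C10 enolate, secured by adding 8 cold before proton exchange can move the enolate to C6; and closure in the fused sense, secured because only the fused ketol can dehydrate to a conjugated enone.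

Step 7
Reactants: 13 (4aR,5R,6S)-5-[(dimethylphenylsilyl)methyl]-5,6-dimethyl-4,4a,5,6,7,8-hexahydronaphthalen-2(3H)-one
Product: 15 (4aR,5R,6S)-5-[(dimethylphenylsilyl)methyl]-1,1,5,6-tetramethyl-3,4,4a,5,6,7-hexahydronaphthalen-2(1H)-one, via monomethyl ketone 14 (not isolated)
Conditions: KOt-Bu (3 equiv), MeI (excess), t-BuOH/THF, 0 → 25 °C
Reagents that add atoms: iodomethane, CI
Why: Deconjugative gem-dimethylation of a C4=C5 enone: loss of H6 gives the heteroannular dienolate, which is methylated at C4 to 14, and the doubly activated C4–H of 14 is removed and methylated again, locking the alkene at C5=C6. H10 is tertiary, screened by the quaternary C9, and its loss would put a tetrasubstituted alkene beside that centre, so H6 should be preferred.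

Step 8
Reactants: 15 (4aR,5R,6S)-5-[(dimethylphenylsilyl)methyl]-1,1,5,6-tetramethyl-3,4,4a,5,6,7-hexahydronaphthalen-2(1H)-one
Product: 16 (2S,4aR,5R,6S)-5-[(dimethylphenylsilyl)methyl]-1,1,5,6-tetramethyl-1,2,3,4,4a,5,6,7-octahydronaphthalen-2-ol
Conditions: LiBH(s-Bu)3, THF, −78 °C; then NaOH, H2O2, 0 °C
Reagents that add atoms: none
Why: Bulky trialkylborohydride reduction of a ketone beside a quaternary carbon; in the ring A chair fixed by the axial H10 the hydride should arrive along the equatorial direction, giving the axial 3S alcohol, as is usual for 4,4-dimethyl-3-ketones.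

Step 9
Reactants: 16 (2S,4aR,5R,6S)-5-[(dimethylphenylsilyl)methyl]-1,1,5,6-tetramethyl-1,2,3,4,4a,5,6,7-octahydronaphthalen-2-ol
Product: 17 (2S,4aR,5R,6S)-5-(hydroxymethyl)-1,1,5,6-tetramethyl-1,2,3,4,4a,5,6,7-octahydronaphthalen-2-ol
Conditions: KH, t-BuOOH, N-methylpyrrolidone, 25 °C; then Bu4NF, 70 °C
Reagents that add atoms: tert-butyl hydroperoxide, CC(C)(C)OO
Why: Fleming–Tamao oxidation under basic conditions: the peroxide anion adds to silicon, phenyl and then the C11 methylene migrate from silicon to oxygen, and fluoride-assisted cleavage frees the primary alcohol. No electrophile is present, so the C5=C6 alkene should survive.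

Step 10
Reactants: 18 isofraxidin (7-hydroxy-6,8-dimethoxy-2H-chromen-2-one)
Product: 19 6,8-dimethoxy-2-oxo-2H-chromen-7-yl trifluoromethanesulfonate
Conditions: Tf2O, pyridine, CH2Cl2, 0 °C
Reagents that add atoms: trifluoromethanesulfonic anhydride, O=S(=O)(OS(=O)(=O)C(F)(F)F)C(F)(F)F
Why: O-sulfonylation of an acidic phenol; the lactone is inert to these conditions.

Step 11
Reactants: 19 6,8-dimethoxy-2-oxo-2H-chromen-7-yl trifluoromethanesulfonate
Product: 20 7-bromo-6,8-dimethoxy-2H-chromen-2-one
Conditions: Pd2(dba)3 (2.5 mol %), t-BuBrettPhos (7.5 mol %), KBr, KF, 1,4-dioxane, 130 °C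
Reagents that add atoms: potassium bromide, [K+].[Br-]
Why: Palladium-catalysed conversion of an aryl triflate into an aryl bromide: oxidative addition, triflate–bromide exchange and C–Br reductive elimination from a bulky biarylphosphine complex, the last favoured by the two ortho substituents.

Step 12
Reactants: 17 (2S,4aR,5R,6S)-5-(hydroxymethyl)-1,1,5,6-tetramethyl-1,2,3,4,4a,5,6,7-octahydronaphthalen-2-ol; 20 7-bromo-6,8-dimethoxy-2H-chromen-2-one
Product: 21 7-{[(1R,2S,6S,8aR)-6-hydroxy-1,2,5,5-tetramethyl-1,2,3,5,6,7,8,8a-octahydronaphthalen-1-yl]methoxy}-6,8-dimethoxy-2H-chromen-2-one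
Conditions: [Pd(allyl)Cl]2 (2.5 mol %), RockPhos (6 mol %), Cs2CO3, toluene, 90 °C
Reagents that add atoms: none
Why: Buchwald–Hartwig etherification of a primary alcohol with an aryl bromide; the bond forms at the aryl carbon, so the neopentyl C11 is never a reaction centre, and the ortho methoxy groups and the electron-poor coumarin ring favour C–O reductive elimination. The primary alkoxide should bind palladium in preference to the axial C3 hydroxyl, which is shielded by the gem-dimethyl group, and carbonate in toluene should leave the lactone closed.

## Compound list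

1 | 4-methylcyclohexanone | CC1CCC(=O)CC1 | starting material
2 | (S)-trimethyl[(4-methylcyclohex-1-en-1-yl)oxy]silane | C[C@H]1CCC(O[Si](C)(C)C)=CC1 | intermediate
3 | (S)-4-methylcyclohex-2-en-1-one | C[C@H]1CCC(=O)C=C1 | intermediate
4 | trimethyl{[(3R,4S)-3,4-dimethylcyclohex-1-en-1-yl]oxy}silane | C[C@H]1CCC(O[Si](C)(C)C)=C[C@@H]1C | intermediate
5 | (S)-3,4-dimethylcyclohex-2-en-1-one | CC1=CC(=O)CC[C@@H]1C | intermediate
6 | (chloromethyl)dimethylphenylsilane | C[Si](C)(CCl)c1ccccc1 | starting material
7 | [(dimethylphenylsilyl)methyl]magnesium chloride | C[Si](C)(C[Mg]Cl)c1ccccc1 | intermediate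
8 | 3-(trimethylsilyl)but-3-en-2-one | CC(=O)C(=C)[Si](C)(C)C | starting material
9 | chloromagnesium (3R,4S)-3-[(dimethylphenylsilyl)methyl]-3,4-dimethylcyclohex-1-en-1-olate (not isolated) | C[Si](C)(c1ccccc1)C[C@@]1(C)C=C(O[Mg]Cl)CC[C@@H]1C | intermediate
10 | (2S,3R,4S)-3-[(dimethylphenylsilyl)methyl]-3,4-dimethyl-2-[3-oxo-2-(trimethylsilyl)butyl]cyclohexan-1-one, both epimers at the silyl-bearing side-chain carbon, present as its magnesium enolate until methanol is added (not isolated) | C[Si](C)(c1ccccc1)C[C@@]1(C)[C@H](CC(C(C)=O)[Si](C)(C)C)C(=O)CC[C@@H]1C | intermediate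
11 | (2S,3R,4S)-3-[(dimethylphenylsilyl)methyl]-3,4-dimethyl-2-(3-oxobutyl)cyclohexan-1-one (not isolated) | C[Si](C)(c1ccccc1)C[C@@]1(C)[C@H](CCC(C)=O)C(=O)CC[C@@H]1C | intermediate
12 | (4aS,5R,6S)-5-[(dimethylphenylsilyl)methyl]-8a-hydroxy-5,6-dimethyloctahydronaphthalen-2(1H)-one, either configuration at C8a (not isolated) | C[Si](C)(c1ccccc1)C[C@@]1(C)[C@@H]2CCC(=O)CC2(O)CC[C@@H]1C | intermediate
13 | (4aR,5R,6S)-5-[(dimethylphenylsilyl)methyl]-5,6-dimethyl-4,4a,5,6,7,8-hexahydronaphthalen-2(3H)-one | C[Si](C)(c1ccccc1)C[C@@]1(C)[C@@H]2CCC(=O)C=C2CC[C@@H]1C | intermediate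
14 | (4aR,5R,6S)-5-[(dimethylphenylsilyl)methyl]-1,5,6-trimethyl-3,4,4a,5,6,7-hexahydronaphthalen-2(1H)-one, either configuration at C1 (not isolated) | C[Si](C)(c1ccccc1)C[C@@]1(C)[C@@H]2CCC(=O)C(C)C2=CC[C@@H]1C | intermediate
15 | (4aR,5R,6S)-5-[(dimethylphenylsilyl)methyl]-1,1,5,6-tetramethyl-3,4,4a,5,6,7-hexahydronaphthalen-2(1H)-one | C[Si](C)(c1ccccc1)C[C@@]1(C)[C@@H]2CCC(=O)C(C)(C)C2=CC[C@@H]1C | intermediate
16 | (2S,4aR,5R,6S)-5-[(dimethylphenylsilyl)methyl]-1,1,5,6-tetramethyl-1,2,3,4,4a,5,6,7-octahydronaphthalen-2-ol | C[Si](C)(c1ccccc1)C[C@@]1(C)[C@@H]2CC[C@H](O)C(C)(C)C2=CC[C@@H]1C | intermediate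
17 | (2S,4aR,5R,6S)-5-(hydroxymethyl)-1,1,5,6-tetramethyl-1,2,3,4,4a,5,6,7-octahydronaphthalen-2-ol | OC[C@@]1(C)[C@@H]2CC[C@H](O)C(C)(C)C2=CC[C@@H]1C | intermediate
18 | isofraxidin (7-hydroxy-6,8-dimethoxy-2H-chromen-2-one) | COc1cc2ccc(=O)oc2c(OC)c1O | starting material
19 | 6,8-dimethoxy-2-oxo-2H-chromen-7-yl trifluoromethanesulfonate | COc1cc2ccc(=O)oc2c(OC)c1OS(=O)(=O)C(F)(F)F | intermediate
20 | 7-bromo-6,8-dimethoxy-2H-chromen-2-one | COc1cc2ccc(=O)oc2c(OC)c1Br | intermediate
21 | 7-{[(1R,2S,6S,8aR)-6-hydroxy-1,2,5,5-tetramethyl-1,2,3,5,6,7,8,8a-octahydronaphthalen-1-yl]methoxy}-6,8-dimethoxy-2H-chromen-2-one | COc1cc2ccc(=O)oc2c(OC)c1OC[C@@]1(C)[C@@H]2CC[C@H](O)C(C)(C)C2=CC[C@@H]1C | target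

## Step count and least certain steps

Total step count: 12. Longest linear sequence: 9 steps (steps 1 to 4, 6 to 9 and 12). Step 5 and steps 10 and 11 are side branches.

**Step 6 (key step).** Transfer of the bulky silylmethyl group to a doubly substituted β-carbon may be slow and let 1,2-addition compete. The hindered magnesium enolate may exchange protons with the methyl ketone of 8, or move to C6, faster than it adds. Fallback, from 5 and 7 back to 13: the copper-catalysed addition is run with Me3SiCl present and the product is isolated as {[(3R,4S)-3-[(dimethylphenylsilyl)methyl]-3,4-dimethylcyclohex-1-en-1-yl]oxy}trimethylsilane F1. MeLi in THF then releases lithium (3R,4S)-3-[(dimethylphenylsilyl)methyl]-3,4-dimethylcyclohex-1-en-1-olate F2 regiospecifically. F2 is treated with 8 at −78 °C, and NaOMe in methanol carries 10 through 11 and 12 to 13. This separates the two bond formations and replaces the magnesium enolate with a more reactive lithium enolate.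

**Step 12.** The palladium alkoxide is crowded on both sides (neopentyl alcohol, 2,6-dimethoxyaryl group). β-Hydride elimination may therefore outrun C–O reductive elimination, which would reduce 20 and oxidise C11. Arylation or oxidation at the C3 hydroxyl and carbonate-induced lactone opening are lesser risks. Fallback, from 17 and 18 directly to 21: the bond polarity is reversed and isofraxidin 18 is alkylated by the primary hydroxyl of 17 in a Mitsunobu-type reaction with Bu3P=CHCN in toluene at 110 °C, a reagent suited to hindered alcohols. The hindered C3 hydroxyl is expected to stay out. The weakness of this fallback is that substitution then takes place at the neopentyl C11. It makes no new compound.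

**Step 9.** Attack of the peroxide anion on a silicon atom that carries a neopentyl-type group may be incomplete, which would leave silane or partly oxidised siloxanes. Fallback, from 16 back to 17: Birch reduction (Li, NH3, THF, t-BuOH, −78 °C) turns the phenyl ring into a cyclohexadienyl group and gives (2S,4aR,5R,6S)-5-{[(cyclohexa-2,5-dien-1-yl)dimethylsilyl]methyl}-1,1,5,6-tetramethyl-1,2,3,4,4a,5,6,7-octahydronaphthalen-2-ol F3. Its allylic C–Si bond is cleaved by Bu4NF, and the resulting fluorosilane is oxidised with KF, KHCO3 and H2O2 to 17. The isolated trisubstituted alkene is not reduced under Birch conditions.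

**Step 7.** Removal of H10 in place of H6 would lead to the C5=C10 isomer and destroy the C10 stereocentre. Excess base and iodomethane may also methylate C2. Fallback, from 13 back to 15: the dienolate regiochemistry is fixed at an isolable stage. Isopropenyl acetate and TsOH at reflux give (4aR,5R,6S)-5-[(dimethylphenylsilyl)methyl]-5,6-dimethyl-3,4,4a,5,6,7-hexahydronaphthalen-2-yl acetate F4 under thermodynamic control, and any homoannular isomer is removed. MeLi (2 equiv) in 1,2-dimethoxyethane releases lithium (4aR,5R,6S)-5-[(dimethylphenylsilyl)methyl]-5,6-dimethyl-3,4,4a,5,6,7-hexahydronaphthalen-2-olate F5. Iodomethane then gives 14, now isolated, and KOt-Bu with iodomethane removes the C4–H of 14 and gives 15.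

**Step 11.** Oxidative addition into a triflate flanked by two methoxy groups may be slow, and fluoride or bromide may cleave the S–O bond and return 18. Fallback, from 19 back to 20: Miyaura borylation (PdCl2(dppf), bis(pinacolato)diboron, KOAc, 1,4-dioxane, 90 °C) gives 6,8-dimethoxy-7-(4,4,5,5-tetramethyl-1,3,2-dioxaborolan-2-yl)-2H-chromen-2-one F6. Bromodeboronation with CuBr2 (divalent copper) in aqueous methanol then gives 20.

## Further compounds

F1 | step 6 | {[(3R,4S)-3-[(dimethylphenylsilyl)methyl]-3,4-dimethylcyclohex-1-en-1-yl]oxy}trimethylsilane | C[Si](C)(c1ccccc1)C[C@@]1(C)C=C(O[Si](C)(C)C)CC[C@@H]1C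
F2 | step 6 | lithium (3R,4S)-3-[(dimethylphenylsilyl)methyl]-3,4-dimethylcyclohex-1-en-1-olate | C[Si](C)(c1ccccc1)C[C@@]1(C)C=C(O[Li])CC[C@@H]1C
F0 | step 12 | none | none
F3 | step 9 | (2S,4aR,5R,6S)-5-{[(cyclohexa-2,5-dien-1-yl)dimethylsilyl]methyl}-1,1,5,6-tetramethyl-1,2,3,4,4a,5,6,7-octahydronaphthalen-2-ol | C[Si](C)(C1C=CCC=C1)C[C@@]1(C)[C@@H]2CC[C@H](O)C(C)(C)C2=CC[C@@H]1C
F4 | step 7 | (4aR,5R,6S)-5-[(dimethylphenylsilyl)methyl]-5,6-dimethyl-3,4,4a,5,6,7-hexahydronaphthalen-2-yl acetate | C[Si](C)(c1ccccc1)C[C@@]1(C)[C@@H]2CCC(OC(C)=O)=CC2=CC[C@@H]1C
F5 | step 7 | lithium (4aR,5R,6S)-5-[(dimethylphenylsilyl)methyl]-5,6-dimethyl-3,4,4a,5,6,7-hexahydronaphthalen-2-olate | C[Si](C)(c1ccccc1)C[C@@]1(C)[C@@H]2CCC(O[Li])=CC2=CC[C@@H]1C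
F6 | step 11 | 6,8-dimethoxy-7-(4,4,5,5-tetramethyl-1,3,2-dioxaborolan-2-yl)-2H-chromen-2-one | COc1cc2ccc(=O)oc2c(OC)c1B1OC(C)(C)C(C)(C)O1
A1 | alternative 1 | 2,2-dimethyl-3-vinylcyclohex-3-en-1-one | C=CC1=CCCC(=O)C1(C)C
A2 | alternative 1 | tiglaldehyde ((E)-2-methylbut-2-enal) | C/C=C(\C)C=O
A3 | alternative 1 | ring A/B keto aldehyde with C5=C6, C3 ketone and C11 formyl group | O=C[C@@]1(C)[C@@H]2CCC(=O)C(C)(C)C2=CC[C@@H]1C
A4 | alternative 2 | open-ring B keto aldehyde with C5 ketone, C6 aldehyde and both hydroxyls as tert-butyldimethylsilyl ethers | O=CC[C@H](C)[C@@](C)(CO[Si](C)(C)C(C)(C)C)[C@@H]1CC[C@H](O[Si](C)(C)C(C)(C)C)C(C)(C)C1=O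
A5 | alternative 2 | bis(tert-butyldimethylsilyl) ether of diol 17 | CC(C)(C)[Si](C)(C)OC[C@@]1(C)[C@@H]2CC[C@H](O[Si](C)(C)C(C)(C)C)C(C)(C)C2=CC[C@@H]1C
A6 | alternative 3 | ring A cyclohexene (C5=C10) with a C6–C9 chain ending in a 1,1-disubstituted alkene that carries the isofraxidin ether, C3 hydroxyl as tert-butyldimethylsilyl ether | C=C(COc1c(OC)cc2ccc(=O)oc2c1OC)[C@@H](C)CCC1=CCC[C@H](O[Si](C)(C)C(C)(C)C)C1(C)C
A7 | alternative 3 | 3-O-tert-butyldimethylsilyl ether of 21 | COc1cc2ccc(=O)oc2c(OC)c1OC[C@@]1(C)[C@@H]2CC[C@H](O[Si](C)(C)C(C)(C)C)C(C)(C)C2=CC[C@@H]1C
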